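## Analysis of the target

The target is a meta-terphenyl built from three phloroglucinol rings joined by two carbon–carbon bonds: ring A (atoms a1–a6), central ring B (b1–b6) and ring C (c1–c6), with a6 bonded to b1 and b3 bonded to c1 (lower-case locants denote ring atoms throughout). Oxygen sits on a1 (the hydrogen sulfate), a3 and a5, on b2, b4 and b6, and on c2, c4 and c6; b5 is the only CH of ring B. There is no stereocentre. The a6–b1 axis has four ortho oxygens and becomes formally stereogenic once a1 and a5 differ, but the target is specified without axial configuration, and the b3–c1 axis carries a symmetric ring. The sensitive features are the aryl sulfate monoester, which is stable as a salt but hydrolyses in acid, and eight phenols on very electron-rich rings, which oxidise in air when free and alkylate on carbon as well as on oxygen. The difficulty is twofold: both biaryl bonds are tetra-ortho-oxygenated and so among the hardest to make by cross-coupling, and one oxygen (a1, equivalent by symmetry to a5, c2 and c6 in the parent nonaol) must be singled out for sulfation. The strategy rests on ring B, a 2,4-diarylphloroglucinol: b1–b2–b3 with both aryl groups is the skeleton of a 1,3-diarylacetone, and b4–b5–b6 is a malonyl unit. If ring B is closed last from these two pieces, the hindered biaryl bonds exist beforehand as ordinary aryl–CH2 bonds, and the oxygen to be sulfated can be marked on the ring A building block before the rings are joined.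

## Retrosynthetic reasoning

Target 24 is reached from the octabenzyl sodium sulfate 22 by cleaving the eight O–CH2Ph bonds and protonating the resulting salt 23. Benzyl is used on all eight hydroxyls so that one neutral hydrogenolysis ends the synthesis; the sulfate monoanion is not reduced, and the oxidation-prone free polyphenol appears only in the last flask. The forward step must remove every benzyl group, including the hindered one on the b2 oxygen, and leave the S–O bonds alone.

Salt 22 is cut at the O–S bond to phenol 21, whose only free hydroxyl is on a1. Sulfating here asks no selectivity of the reagent and keeps the sulfate away from every basic or organometallic step. Phenol 21 comes from acetal 20 by acid removal of the methoxymethyl group, and 20 from triol 19 by benzylation of the three ring B oxygens. The a1 oxygen is thus the one oxygen that carries an acid-labile group from the moment the ring A building block is made.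

Triol 19 is cut at b1–b6 and b3–b4, which removes b4–b5–b6 as malonic ester 16 and leaves ketone 15. These bonds are chosen over a6–b1 and b3–c1 because cutting the biaryl bonds would demand two couplings between carbons that each carry two ortho oxygens; in 15 the same connections are aryl–CH2 bonds. The cut also uses the latent symmetry of ring B: either benzylic carbon may react first, and both paths give the same arene. The forward reaction must acylate both benzylic carbons of 15 on carbon with the two ester groups of 16 and then aromatise; the three new hydroxyls are the only free ones in 19.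

Ketone 15 is the dealkoxycarbonylation product of β-keto ester 14. Ester 14 is cut between the ketone carbon and the ester-bearing carbon into arylacetic ester 8 (ring C, nucleophile) and arylacetic acid 12 (ring A, acyl donor as imidazolide 13). The extra ester group makes the union a directed Claisen condensation rather than a statistical ketonisation of two arylacetic acids, and it is removed in one neutral step. This avoids 2,4,6-trialkoxybenzyl halides and benzyl organometallics, which ionise or polymerise easily.

Ester 8 and acid 12 are traced to nitriles 6 and 11, and these to aldehydes 4 and 10, by removing the nitrile carbon. The forward homologation uses isocyanide 5 under basic conditions, which the benzyl ethers and the acetal of 10 both tolerate. The arms differ only in the solvolysis of the nitrile: acidic methanolysis for 6, which has no acetal, and alkaline hydrolysis for 11.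

Aldehydes 4 and 10 come from the common phenol 3 by O-alkylation with bromide 2 or chloro ether 9, and 3 comes from trihydroxybenzaldehyde 1 and 2. The hydrogen bond between an ortho hydroxyl and the formyl group leaves exactly one hydroxyl of 1 unalkylated, which marks the future sulfate position in the first step.

## Alternatives that were turned down

Alternative 1: Both outer rings are made at once on a finished ring B. Each outer ring is cut at the two bonds of the hydroxyl-bearing carbon next to the biaryl bond (a1–a2 and a1–a6 in ring A, c2–c1 and c2–c3 in ring C); that carbon comes from CO, and the precursor is the bis(acetoxy enyne) A2.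
- Forward key step: [Rh(CO)2Cl]2 (monovalent rhodium) under CO should induce, in each arm, a 1,2-acyloxy shift of the propargylic acetate to a rhodium vinylcarbene, CO insertion to a dienylketene, 6π-electrocyclisation and tautomerisation. Product A1 has free hydroxyls at a1 and c2, acetates at a3 and c4 and five benzyl ethers.
- For it: two rings and four bonds form in one operation (the chosen route forms one ring and two bonds), the biaryl bonds exist beforehand as aryl–alkenyl bonds, and the oxygens emerge in three distinguishable classes.
- Against it: the two free hydroxyls of A1 are the symmetry-related a1 and c2 positions, so monosulfation would be statistical. The alkene carbon that must bond to the ketene carbon bears a di-ortho-substituted aryl group, twice in one molecule, and the vinylcarbene can instead close to a cyclopentenone (Rautenstrauch-type path). A2 has two stereocentres and two enol ether double bonds of undefined configuration and needs a long two-directional sequence.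
- Comparison: it is stronger in the bond-forming power of its key step. The chosen route offers a single marked oxygen from the first step and a precursor made from two aldehydes by routine reactions.

Alternative 2: Ring B is cut at b1–b2 and b5–b6 into two halves of similar size: the 4-arylcyclobutenone A4 carrying ring C, and the aryl siloxyalkyne A5 carrying ring A with its sulfate already present as a trichloroethyl diester.
- Forward key step (Danheiser benzannulation): on heating, A4 should open to a vinylketene and add to A5 in a [2+2] cycloaddition; the new cyclobutenone opens and recloses by 6π-electrocyclisation. Phenol A3 results, with a free hydroxyl at b2, silyl ethers at a5 and b6, the protected sulfate at a1 and five benzyl ethers.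
- For it: it is convergent, thermal and neutral, its regiochemistry follows from the polarity of ketene and ynol ether, and the sulfate is installed early in protected form, so no late sulfation of a hindered phenol is needed. On these points it is stronger than the chosen route.
- Against it: the bimolecular [2+2] step must join the ketene carbonyl carbon to an alkyne carbon bearing a di-ortho-substituted aryl ring while the other ketene terminus bears the second such ring. A5 combines an acid-sensitive siloxyalkyne with a base- and nucleophile-sensitive sulfate diester, and the usual ester-to-ynolate route to siloxyalkynes uses excess alkyllithium, so the order of events in making A5 is unresolved. A3 still needs three kinds of protecting group removed.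
- Comparison: two multistep components plus the end game exceed the step count of the chosen route. The chosen route has a less precedented key step but brings unhindered sp3 carbons together where A4 and A5 must join crowded sp and sp2 carbons.

Alternative 3: Ring C is made last by cutting c2–c3, which turns it into the 4-hydroxy-6-methylpyran-2-one ring of A7, attached through its carbon 3 to the finished ring A–ring B biaryl.
- Forward key step: Mg(OMe)2 and then NaOMe in hot methanol should open the lactone to a 3,5-dioxo ester, and the carbanion of the terminal methyl group attacks the ester carbon (Claisen closure). Product A6 has ring C as a free triol, the acetal on a1 and the other oxygens benzylated.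
- For it: the ring-forming step is purely intramolecular and a close analogue of the base-induced conversion of 3,5-dioxo esters into phloroglucinols, so its key step is better precedented than the chosen one. A6 also shares the protecting-group logic of 19.
- Against it: it builds an outer ring, so a6–b1 and the bond from b3 to the pyranone must already exist and have to be made by coupling at tetra-ortho-substituted carbons; the main difficulty is moved, not removed. The closure uses the least acidic carbon (a methyl group) against an ester whose α-carbon carries the bulky biaryl, and three benzylations still follow.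
- Comparison: the linear build-up of biaryl, pyranone and ring C should be longer than the chosen convergent route, which creates both biaryl connections in the operation that closes ring B.

Key step: step 10

Assumption: the target is taken as the free aryl hydrogen sulfate as drawn, without defined configuration at the a6–b1 axis; it is liberated from its sodium salt 23 in the last operation and would be stored as that salt, because aryl hydrogen sulfates hydrolyse in their acid form.

## Route

Step 1
Reactants: 1 2,4,6-trihydroxybenzaldehyde; 2 benzyl bromide
Product: 3 2,4-bis(benzyloxy)-6-hydroxybenzaldehyde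
Conditions: BnBr (2.1 equiv), K2CO3 (2.2 equiv), DMF, 0 °C → rt
Reagents that add atoms: benzyl bromide 2, BrCc1ccccc1
Why: Williamson etherification; the para hydroxyl and one ortho hydroxyl are alkylated, whereas the last ortho hydroxyl is held in a hydrogen bond to the formyl oxygen and is much less nucleophilic, so the reaction should stop at the bis-ether under mild conditions.

Step 2
Reactants: 3 2,4-bis(benzyloxy)-6-hydroxybenzaldehyde; 2 benzyl bromide
Product: 4 2,4,6-tris(benzyloxy)benzaldehyde
Conditions: BnBr (1.5 equiv), K2CO3, n-Bu4NI (cat.), DMF, 70 °C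
Reagents that add atoms: benzyl bromide 2, BrCc1ccccc1
Why: Williamson etherification of the chelated phenol, forced by heat and iodide catalysis; the formyl group lowers the carbon nucleophilicity of the ring and so disfavours C-benzylation.

Step 3
Reactants: 4 2,4,6-tris(benzyloxy)benzaldehyde; 5 p-toluenesulfonylmethyl isocyanide (TosMIC)
Product: 6 2-[2,4,6-tris(benzyloxy)phenyl]acetonitrile
Conditions: TosMIC (1.2 equiv), t-BuOK (2.4 equiv), DME, −50 °C; then MeOH, reflux
Reagents that add atoms: TosMIC 5, Cc1ccc(cc1)S(=O)(=O)C[N+]#[C-]
Why: van Leusen reductive cyanation; the TosMIC anion adds to the aldehyde and closes to an oxazoline, and base-induced ring opening, deformylation by methanol and loss of sulfinate should give the arylacetonitrile with one more carbon; adding methanol only after the cold addition suppresses oxazole formation.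

Step 4
Reactants: 6 2-[2,4,6-tris(benzyloxy)phenyl]acetonitrile
Product: 8 methyl 2-[2,4,6-tris(benzyloxy)phenyl]acetate, via imidate hydrochloride 7 (not isolated)
Conditions: HCl (4 M in dioxane), MeOH/CH2Cl2, 0 °C → rt; then H2O, rt
Reagents that add atoms: methanol, CO; water, O
Why: Pinner reaction; HCl and methanol add to the nitrile to give the imidate hydrochloride, which water hydrolyses to the methyl ester, and aryl benzyl ethers tolerate methanolic HCl at room temperature.

Step 5
Reactants: 3 2,4-bis(benzyloxy)-6-hydroxybenzaldehyde; 9 chloromethyl methyl ether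
Product: 10 2,4-bis(benzyloxy)-6-(methoxymethoxy)benzaldehyde
Conditions: MOMCl (2 equiv), i-Pr2NEt (3 equiv), CH2Cl2, 0 → 40 °C
Reagents that add atoms: chloromethyl methyl ether 9, COCCl
Why: O-alkylation of the phenol by the α-chloro ether through its oxocarbenium ion; excess reagent and base are used because the phenol is chelated to the aldehyde.

Step 6
Reactants: 10 2,4-bis(benzyloxy)-6-(methoxymethoxy)benzaldehyde; 5 TosMIC
Product: 11 2-[2,4-bis(benzyloxy)-6-(methoxymethoxy)phenyl]acetonitrile
Conditions: TosMIC (1.2 equiv), t-BuOK (2.4 equiv), DME, −50 °C; then MeOH, reflux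
Reagents that add atoms: TosMIC 5, Cc1ccc(cc1)S(=O)(=O)C[N+]#[C-]
Why: van Leusen reductive cyanation as in step 3; the conditions are basic throughout, so the methoxymethyl ether is not at risk.

Step 7
Reactants: 11 2-[2,4-bis(benzyloxy)-6-(methoxymethoxy)phenyl]acetonitrile
Product: 12 2-[2,4-bis(benzyloxy)-6-(methoxymethoxy)phenyl]acetic acid
Conditions: KOH, HOCH2CH2OH/H2O, 120 °C; then AcOH to pH 5, 0 °C
Reagents that add atoms: potassium hydroxide, [K+].[OH-]; water, O
Why: Alkaline nitrile hydrolysis via the primary amide; benzyl and methoxymethyl ethers are stable to hydroxide, and acidification with acetic acid to about pH 5 frees the acid without touching the acetal.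

Step 8
Reactants: 12 2-[2,4-bis(benzyloxy)-6-(methoxymethoxy)phenyl]acetic acid; 8 methyl 2-[2,4,6-tris(benzyloxy)phenyl]acetate
Product: 14 methyl 4-[2,4-bis(benzyloxy)-6-(methoxymethoxy)phenyl]-3-oxo-2-[2,4,6-tris(benzyloxy)phenyl]butanoate (racemic), via acyl imidazolide 13 (not isolated)
Conditions: 12, CDI (1.1 equiv), THF, rt; 8 (1.2 equiv), LiHMDS (3.4 equiv), THF, −78 °C, then the solution of 13, −78 → 0 °C; AcOH
Reagents that add atoms: none
Why: Directed crossed Claisen condensation; the preformed lithium enolate of 8 is C-acylated by acyl imidazolide 13, the excess base takes up the liberated imidazole and the acidic β-keto ester, and any ketene formed from 13 by proton loss is captured by the same enolate to give the same product.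

Step 9
Reactants: 14 the β-keto ester of step 8
Product: 15 1-[2,4-bis(benzyloxy)-6-(methoxymethoxy)phenyl]-3-[2,4,6-tris(benzyloxy)phenyl]propan-2-one
Conditions: LiCl, H2O, DMSO, 130 °C
Reagents that add atoms: none
Why: Krapcho dealkoxycarbonylation; chloride attacks the ester methyl group, the β-keto carboxylate loses CO2 and the enolate is protonated by water, all under neutral conditions that spare the ethers.

Step 10
Reactants: 15 1-[2,4-bis(benzyloxy)-6-(methoxymethoxy)phenyl]-3-[2,4,6-tris(benzyloxy)phenyl]propan-2-one; 16 dimethyl malonate
Product: 19 2-[2,4-bis(benzyloxy)-6-(methoxymethoxy)phenyl]-4-[2,4,6-tris(benzyloxy)phenyl]benzene-1,3,5-triol, via ring A side dioxo ester 17 (not isolated), via ring C side dioxo ester 18 (not isolated)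
Conditions: 16 (3 equiv), NaOMe (6 equiv), MeOH/toluene, reflux with MeOH distilled off (to 110 °C), Ar; then aq NaH2PO4, 0 °C
Reagents that add atoms: dimethyl malonate 16, COC(=O)CC(=O)OC
Why: Proposed new method: methoxide equilibrates ketone 15 with its two benzylic enolates, and C-acylation of either by the malonic ester (or by the methoxycarbonylketene that sodiomalonate can shed on heating) gives dioxo ester 17 or 18 (bond b1–b6 or b3–b4), held as its β-dicarbonyl anion. The remaining benzylic carbon is then deprotonated in a minor equilibrium and attacks the ester carbonyl in a 6-(enolendo)-exo-trig Claisen (Dieckmann-type) closure that forms the second bond and ring B; the triketo form of the product tautomerises at once to phloroglucinol 19, which leaves all equilibria as its phenoxide. The closest known reaction types are the twofold Claisen condensation of dibenzyl ketone with dialkyl oxalates, the self-condensation of malonic esters to phloroglucinol carboxylates and the base-induced cyclisation of 3,5-dioxo esters to phloroglucinols; joining a 1,3-diarylacetone with a malonic ester in one operation is not established. No stereocentre is created, and the two aryl–CH2 bonds of 15 become the biaryl bonds, so no hindered aryl–aryl bond has to be formed. The step needs acylation at both benzylic carbons and on carbon rather than oxygen: 17 and 18 converge on the same ring, the lactones of O-acylation (F3 and F4 of the fallback) are reopened by methoxide, and only aromatisation is irreversible. Excess base and removal of methanol are used because sodiomalonate is a poor acyl donor and the hindered ketone is weakly acidic; benzyl and methoxymethyl ethers are inert to alkoxide, and the air-sensitive triol is best carried crude into step 11.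

Step 11
Reactants: 19 the triol of step 10; 2 benzyl bromide
Product: 20 1,3,5-tris(benzyloxy)-2-[2,4-bis(benzyloxy)-6-(methoxymethoxy)phenyl]-4-[2,4,6-tris(benzyloxy)phenyl]benzene
Conditions: BnBr (4 equiv), Cs2CO3, DMF, rt → 50 °C, Ar
Reagents that add atoms: benzyl bromide 2, BrCc1ccccc1
Why: Williamson etherification of the three ring B phenols with a caesium base in a dipolar aprotic solvent, which favours O- over C-alkylation; the hindered b2 phenol needs mild heating.

Step 12
Reactants: 20 the octabenzyl methoxymethyl ether of step 11
Product: 21 3,5-bis(benzyloxy)-2-{2,4,6-tris(benzyloxy)-3-[2,4,6-tris(benzyloxy)phenyl]phenyl}phenol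
Conditions: HCl (2 M aq), MeOH/THF, 50 °C
Reagents that add atoms: none
Why: Acid-catalysed acetal exchange with methanol removes the methoxymethyl group; aryl benzyl ethers are stable to dilute methanolic HCl.

Step 13
Reactants: 21 the phenol of step 12
Product: 22 sodium 3,5-bis(benzyloxy)-2-{2,4,6-tris(benzyloxy)-3-[2,4,6-tris(benzyloxy)phenyl]phenyl}phenyl sulfate
Conditions: SO3·pyridine (5 equiv), pyridine, 55 °C; then aq NaHCO3
Reagents that add atoms: sulfur trioxide pyridine complex, [O-]S(=O)(=O)[n+]1ccccc1; sodium hydrogencarbonate, [Na+].OC([O-])=O
Why: O-sulfation of the single free phenol by the sulfur trioxide–amine complex; exchanging pyridinium for sodium gives a storable salt and removes pyridine, which would inhibit the palladium-catalysed hydrogenolysis that follows.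

Step 14
Reactants: 22 the sodium sulfate of step 13
Product: 24 3,5-dihydroxy-2-[2,4,6-trihydroxy-3-(2,4,6-trihydroxyphenyl)phenyl]phenyl hydrogen sulfate (target CNP0244954.0), via sodium salt of the target 23 (not isolated)
Conditions: H2 (1 atm), Pd(OH)2/C, THF/MeOH, rt; filtration under Ar; then HCl (1.0 equiv, aq), 0 °C, C18 desalting, freeze-drying
Reagents that add atoms: none
Why: Hydrogenolysis of the eight aryl benzyl ethers; aryl sulfate monoester salts are inert to these conditions, and cold protonation with one equivalent of acid followed by desalting should give the free hydrogen sulfate.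

## Compound list

1 | 2,4,6-trihydroxybenzaldehyde | O=Cc1c(O)cc(O)cc1O | starting material
2 | benzyl bromide | BrCc1ccccc1 | starting material
3 | 2,4-bis(benzyloxy)-6-hydroxybenzaldehyde | O=Cc1c(O)cc(OCc2ccccc2)cc1OCc1ccccc1 | intermediate
4 | 2,4,6-tris(benzyloxy)benzaldehyde | O=Cc1c(OCc2ccccc2)cc(OCc2ccccc2)cc1OCc1ccccc1 | intermediate
5 | p-toluenesulfonylmethyl isocyanide (TosMIC) | Cc1ccc(cc1)S(=O)(=O)C[N+]#[C-] | starting material
6 | 2-[2,4,6-tris(benzyloxy)phenyl]acetonitrile | N#CCc1c(OCc2ccccc2)cc(OCc2ccccc2)cc1OCc1ccccc1 | intermediate
7 | methyl 2-[2,4,6-tris(benzyloxy)phenyl]acetimidate hydrochloride | COC(=[NH2+])Cc1c(OCc2ccccc2)cc(OCc2ccccc2)cc1OCc1ccccc1.[Cl-] | intermediate (not isolated)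
8 | methyl 2-[2,4,6-tris(benzyloxy)phenyl]acetate | COC(=O)Cc1c(OCc2ccccc2)cc(OCc2ccccc2)cc1OCc1ccccc1 | intermediate
9 | chloromethyl methyl ether | COCCl | starting material
10 | 2,4-bis(benzyloxy)-6-(methoxymethoxy)benzaldehyde | COCOc1cc(OCc2ccccc2)cc(OCc2ccccc2)c1C=O | intermediate
11 | 2-[2,4-bis(benzyloxy)-6-(methoxymethoxy)phenyl]acetonitrile | COCOc1cc(OCc2ccccc2)cc(OCc2ccccc2)c1CC#N | intermediate
12 | 2-[2,4-bis(benzyloxy)-6-(methoxymethoxy)phenyl]acetic acid | COCOc1cc(OCc2ccccc2)cc(OCc2ccccc2)c1CC(=O)O | intermediate
13 | 2-[2,4-bis(benzyloxy)-6-(methoxymethoxy)phenyl]-1-(imidazol-1-yl)ethan-1-one | COCOc1cc(OCc2ccccc2)cc(OCc2ccccc2)c1CC(=O)n1ccnc1 | intermediate (not isolated)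
14 | methyl 4-[2,4-bis(benzyloxy)-6-(methoxymethoxy)phenyl]-3-oxo-2-[2,4,6-tris(benzyloxy)phenyl]butanoate (racemic) | COC(=O)C(c1c(OCc2ccccc2)cc(OCc2ccccc2)cc1OCc1ccccc1)C(=O)Cc1c(OCOC)cc(OCc2ccccc2)cc1OCc1ccccc1 | intermediate
15 | 1-[2,4-bis(benzyloxy)-6-(methoxymethoxy)phenyl]-3-[2,4,6-tris(benzyloxy)phenyl]propan-2-one | COCOc1cc(OCc2ccccc2)cc(OCc2ccccc2)c1CC(=O)Cc1c(OCc2ccccc2)cc(OCc2ccccc2)cc1OCc1ccccc1 | intermediate
16 | dimethyl malonate | COC(=O)CC(=O)OC | starting material
17 | methyl 4-[2,4-bis(benzyloxy)-6-(methoxymethoxy)phenyl]-3,5-dioxo-6-[2,4,6-tris(benzyloxy)phenyl]hexanoate (racemic) | COC(=O)CC(=O)C(c1c(OCOC)cc(OCc2ccccc2)cc1OCc1ccccc1)C(=O)Cc1c(OCc2ccccc2)cc(OCc2ccccc2)cc1OCc1ccccc1 | intermediate (not isolated)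
18 | methyl 6-[2,4-bis(benzyloxy)-6-(methoxymethoxy)phenyl]-3,5-dioxo-4-[2,4,6-tris(benzyloxy)phenyl]hexanoate (racemic) | COC(=O)CC(=O)C(c1c(OCc2ccccc2)cc(OCc2ccccc2)cc1OCc1ccccc1)C(=O)Cc1c(OCOC)cc(OCc2ccccc2)cc1OCc1ccccc1 | intermediate (not isolated)
19 | 2-[2,4-bis(benzyloxy)-6-(methoxymethoxy)phenyl]-4-[2,4,6-tris(benzyloxy)phenyl]benzene-1,3,5-triol | COCOc1cc(OCc2ccccc2)cc(OCc2ccccc2)c1-c1c(O)cc(O)c(-c2c(OCc3ccccc3)cc(OCc3ccccc3)cc2OCc2ccccc2)c1O | intermediate
20 | 1,3,5-tris(benzyloxy)-2-[2,4-bis(benzyloxy)-6-(methoxymethoxy)phenyl]-4-[2,4,6-tris(benzyloxy)phenyl]benzene | COCOc1cc(OCc2ccccc2)cc(OCc2ccccc2)c1-c1c(OCc2ccccc2)cc(OCc2ccccc2)c(-c2c(OCc3ccccc3)cc(OCc3ccccc3)cc2OCc2ccccc2)c1OCc1ccccc1 | intermediate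
21 | 3,5-bis(benzyloxy)-2-{2,4,6-tris(benzyloxy)-3-[2,4,6-tris(benzyloxy)phenyl]phenyl}phenol | Oc1cc(OCc2ccccc2)cc(OCc2ccccc2)c1-c1c(OCc2ccccc2)cc(OCc2ccccc2)c(-c2c(OCc3ccccc3)cc(OCc3ccccc3)cc2OCc2ccccc2)c1OCc1ccccc1 | intermediate
22 | sodium 3,5-bis(benzyloxy)-2-{2,4,6-tris(benzyloxy)-3-[2,4,6-tris(benzyloxy)phenyl]phenyl}phenyl sulfate | [Na+].[O-]S(=O)(=O)Oc1cc(OCc2ccccc2)cc(OCc2ccccc2)c1-c1c(OCc2ccccc2)cc(OCc2ccccc2)c(-c2c(OCc3ccccc3)cc(OCc3ccccc3)cc2OCc2ccccc2)c1OCc1ccccc1 | intermediate
23 | sodium 3,5-dihydroxy-2-[2,4,6-trihydroxy-3-(2,4,6-trihydroxyphenyl)phenyl]phenyl sulfate | [Na+].[O-]S(=O)(=O)Oc1cc(O)cc(O)c1-c1c(O)cc(O)c(-c2c(O)cc(O)cc2O)c1O | intermediate (not isolated)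
24 | 3,5-dihydroxy-2-[2,4,6-trihydroxy-3-(2,4,6-trihydroxyphenyl)phenyl]phenyl hydrogen sulfate | O=S(=O)(O)Oc1cc(O)cc(O)c1-c1c(O)cc(O)c(-c2c(O)cc(O)cc2O)c1O | target

## Step count and least certain steps

Total step count: 14. Longest linear sequence: 11 steps (1 → 3 → 10 → 11 → 12 → 14 → 15 → 19 → 20 → 21 → 22 → 24; the ring C arm through 4, 6 and 8 is equally long).

Step 10 (key step, proposed new method). The most likely failure is that the first intermolecular C-acylation does not start, because the malonic ester sits as its unreactive sodium enolate while the hindered ketone enolate is present only in low concentration. The sequence could also stall at the lactone of O-acylation, and prolonged heating with methoxide could slowly cleave benzyl ethers or let the phenoxide of 19 oxidise. The fallback keeps the same ring B bonds but forms them stepwise by known reaction types. It sets out from 15: silylation (TMSCl, Et3N, NaI, MeCN) should give the ring A side trimethylsilyl enol ether F1 together with its ring C side regioisomer F2. The mixture is condensed with malonyl dichloride (Et2O, −78 °C → rt, HCl swept out with argon) in the known cyclocondensation of silyl enol ethers to 4-hydroxypyran-2-ones. This should give the 5-(ring A aryl)-6-(ring C benzyl) pyranone F3 and the 5-(ring C aryl)-6-(ring A benzyl) pyranone F4. Mg(OMe)2 in refluxing methanol then opens both lactones to the magnesium chelates of 17 and 18, and NaOMe at higher temperature closes them to 19, where the route is rejoined. The regiochemistry of enol ether formation does not matter, because F3 and F4 converge.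

Step 8. Proton transfer from the acyl imidazolide to the basic enolate may lead to ketene dimerisation or self-condensation of the acyl partner, and C-acylation of the enolate carbon that carries a di-ortho-substituted aryl ring may be slow enough for O-acylation to compete. The fallback replaces the basic lithium enolate by a non-basic magnesium enolate. It sets out from 8: methoxycarbonylation (NaH, dimethyl carbonate, THF, reflux) gives dimethyl 2-[2,4,6-tris(benzyloxy)phenyl]malonate F5, and one ester is saponified (KOH, 1 equiv, MeOH/THF, then mild acid) to the malonic half ester F6. Its magnesium enolate (MgCl2, Et3N, MeCN/THF) is acylated by 13 with loss of CO2 in a decarboxylative Claisen condensation, returning to the route at 14.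

Step 11. The ambident phloroglucinol phenoxide may be benzylated on carbon b5, and etherification of the b2 oxygen between two aryl rings may stay incomplete. The fallback sets out from 19 and uses Mitsunobu etherification with benzyl alcohol (PPh3, DIAD, THF/toluene, rt → 40 °C), in which the phenols react as acids toward the alkoxyphosphonium ion and no free phenoxide is alkylated by a halide. It returns to the route at 20 without a new intermediate.

Step 13. Sulfation of the a1 phenol, which is flanked by the biaryl axis and two ortho benzyloxy groups of ring B, may be slow, and the sulfate may be lost again during work-up or chromatography of the salt. The fallback sets out from 21: 2,2,2-trichloroethyl chlorosulfate (Et3N, DMAP, THF) gives the neutral, chromatographable aryl 2,2,2-trichloroethyl sulfate F7. Reductive removal of the trichloroethyl group (Zn, HCO2NH4, MeOH/THF), which leaves benzyl ethers intact, and sodium exchange return to the route at 22.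

Step 6 (the same applies to step 3). With a di-ortho-alkoxy aldehyde, addition of the TosMIC anion may be slow and the oxazoline may aromatise to an oxazole instead of opening to the nitrile. The fallback sets out from 10 and uses a Jocic-type reductive homologation: trichloromethide addition (CCl3CO2Na, CCl3CO2H, DMF, rt) gives 1-[2,4-bis(benzyloxy)-6-(methoxymethoxy)phenyl]-2,2,2-trichloroethanol F8. NaBH4/NaOH in t-BuOH at 55 °C converts it through the dichloroepoxide, with hydride opening at the benzylic carbon, into acid 12, where the route is rejoined (the nitrile 11 is bypassed).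

## Further compounds

F1 | step 10 | {[1-[2,4-bis(benzyloxy)-6-(methoxymethoxy)phenyl]-3-[2,4,6-tris(benzyloxy)phenyl]prop-1-en-2-yl]oxy}trimethylsilane (alkene geometry undefined) | C[Si](C)(C)OC(=Cc1c(OCOC)cc(OCc2ccccc2)cc1OCc1ccccc1)Cc1c(OCc2ccccc2)cc(OCc2ccccc2)cc1OCc1ccccc1
F2 | step 10 | {[3-[2,4-bis(benzyloxy)-6-(methoxymethoxy)phenyl]-1-[2,4,6-tris(benzyloxy)phenyl]prop-1-en-2-yl]oxy}trimethylsilane (alkene geometry undefined) | C[Si](C)(C)OC(=Cc1c(OCc2ccccc2)cc(OCc2ccccc2)cc1OCc1ccccc1)Cc1c(OCOC)cc(OCc2ccccc2)cc1OCc1ccccc1
F3 | step 10 | 5-[2,4-bis(benzyloxy)-6-(methoxymethoxy)phenyl]-4-hydroxy-6-{[2,4,6-tris(benzyloxy)phenyl]methyl}-2H-pyran-2-one | O=C1C=C(O)C(c2c(OCOC)cc(OCc3ccccc3)cc2OCc2ccccc2)=C(Cc2c(OCc3ccccc3)cc(OCc3ccccc3)cc2OCc2ccccc2)O1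
F4 | step 10 | 6-{[2,4-bis(benzyloxy)-6-(methoxymethoxy)phenyl]methyl}-4-hydroxy-5-[2,4,6-tris(benzyloxy)phenyl]-2H-pyran-2-one | O=C1C=C(O)C(c2c(OCc3ccccc3)cc(OCc3ccccc3)cc2OCc2ccccc2)=C(Cc2c(OCOC)cc(OCc3ccccc3)cc2OCc2ccccc2)O1
F5 | step 8 | dimethyl 2-[2,4,6-tris(benzyloxy)phenyl]malonate | COC(=O)C(C(=O)OC)c1c(OCc2ccccc2)cc(OCc2ccccc2)cc1OCc1ccccc1
F6 | step 8 | 3-methoxy-3-oxo-2-[2,4,6-tris(benzyloxy)phenyl]propanoic acid (racemic) | COC(=O)C(C(=O)O)c1c(OCc2ccccc2)cc(OCc2ccccc2)cc1OCc1ccccc1
F0 | step 11 | none | none
F7 | step 13 | 3,5-bis(benzyloxy)-2-{2,4,6-tris(benzyloxy)-3-[2,4,6-tris(benzyloxy)phenyl]phenyl}phenyl 2,2,2-trichloroethyl sulfate | ClC(Cl)(Cl)COS(=O)(=O)Oc1cc(OCc2ccccc2)cc(OCc2ccccc2)c1-c1c(OCc2ccccc2)cc(OCc2ccccc2)c(-c2c(OCc3ccccc3)cc(OCc3ccccc3)cc2OCc2ccccc2)c1OCc1ccccc1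
F8 | step 6 | 1-[2,4-bis(benzyloxy)-6-(methoxymethoxy)phenyl]-2,2,2-trichloroethanol (racemic) | COCOc1cc(OCc2ccccc2)cc(OCc2ccccc2)c1C(O)C(Cl)(Cl)Cl
A1 | alternative 1 | terphenyl with free hydroxyls at a1 and c2, acetates at a3 and c4 and five benzyl ethers | Oc3cc(OC(C)=O)cc(OCc4ccccc4)c3-c1c(OCc4ccccc4)cc(OCc4ccccc4)c(-c2c(O)cc(OC(C)=O)cc2OCc4ccccc4)c1OCc4ccccc4
A2 | alternative 1 | 1,3,5-tris(benzyloxy)-2,4-bis[3-acetoxy-2-(benzyloxy)pent-1-en-4-yn-1-yl]benzene (configurations undefined) | C#CC(OC(C)=O)C(OCc1ccccc1)=Cc1c(OCc2ccccc2)cc(OCc2ccccc2)c(C=C(OCc2ccccc2)C(OC(C)=O)C#C)c1OCc1ccccc1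
A3 | alternative 2 | terphenyl with free hydroxyl at b2, triisopropylsilyl ethers at a5 and b6, trichloroethyl sulfate at a1 and five benzyl ethers | ClC(Cl)(Cl)COS(=O)(=O)Oc3cc(OCc4ccccc4)cc(O[Si](C(C)C)(C(C)C)C(C)C)c3-c1c(O[Si](C(C)C)(C(C)C)C(C)C)cc(OCc4ccccc4)c(-c2c(OCc4ccccc4)cc(OCc4ccccc4)cc2OCc4ccccc4)c1O
A4 | alternative 2 | 3-(benzyloxy)-4-[2,4,6-tris(benzyloxy)phenyl]cyclobut-2-en-1-one (racemic) | O=C1C=C(OCc2ccccc2)C1c1c(OCc2ccccc2)cc(OCc2ccccc2)cc1OCc1ccccc1
A5 | alternative 2 | 5-(benzyloxy)-3-[(triisopropylsilyl)oxy]-2-{[(triisopropylsilyl)oxy]ethynyl}phenyl 2,2,2-trichloroethyl sulfate | ClC(Cl)(Cl)COS(=O)(=O)Oc1cc(OCc2ccccc2)cc(O[Si](C(C)C)(C(C)C)C(C)C)c1C#CO[Si](C(C)C)(C(C)C)C(C)C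
A6 | alternative 3 | terphenyl with ring C as free triol, methoxymethyl ether at a1 and the other oxygens benzylated | COCOc3cc(OCc4ccccc4)cc(OCc4ccccc4)c3-c1c(OCc4ccccc4)cc(OCc4ccccc4)c(-c2c(O)cc(O)cc2O)c1OCc4ccccc4
A7 | alternative 3 | 3-{2,4,6-tris(benzyloxy)-3-[2,4-bis(benzyloxy)-6-(methoxymethoxy)phenyl]phenyl}-4-hydroxy-6-methyl-2H-pyran-2-one | COCOc1cc(OCc2ccccc2)cc(OCc2ccccc2)c1-c1c(OCc2ccccc2)cc(OCc2ccccc2)c(C2=C(O)C=C(C)OC2=O)c1OCc1ccccc1
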